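**Plan**
1. Retrosynthesis: the seven benzyl ethers come off last. Before that the flavanone is cut at C2–C1″ (aryl group added to a chromone), and that chromone at O1–C2, C2–C3 and C4–C4a back to a free para-phenol.
2. The flavone is cut at C2–C3 and O1–C2 into a 2-hydroxyacetophenone and a 6H-benzo[c]chromen-6-one. The lactone is cut at its biaryl bond and its C–O bond into a 2-bromobenzoic acid and phloroglucinol.
3. Enabling feature: flavone C2 is a carboxyl-level carbon on C1′ of the catechol ring, next to the biaryl carbon C2′, and flavanone C6 has oxygen on both neighbours (C5 and C7). One of these oxygens and that carbon can therefore be held as a six-membered biaryl lactone, which also tells apart the three oxygens of ring A (the phloroglucinol-derived ring of the flavanone).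
4. Forward order: biaryl bond and lactone ring, then lactone opening with closure of the flavone pyranone ring, then the chromone ring on ring A, then the C2 aryl group.
5. Stereochemistry: the only stereocentre, C2 (R), is set by the chiral ligand in a palladium-catalysed conjugate addition of the arylboronic acid and is kept by neutral hydrogenolysis.

Key step: step 6

Remark: the target is defined only at C2; the biaryl axis with three ortho substituents is taken as configurationally labile, so no axial descriptor is carried through the route.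
Remark: the (S)-pyridine-oxazoline ligand is assumed to deliver the aryl group to the same enone face as with simple chromones and cyclic enones, which corresponds to 2R here.

**Step 1**
Reactants: 1 3,4-bis(benzyloxy)benzoic acid
Product: 2 4,5-bis(benzyloxy)-2-bromobenzoic acid
Conditions: Br2 (1.05 equiv), NaOAc, AcOH, rt
Reagents that add atoms: bromine, BrBr
Why: Electrophilic aromatic bromination should go para to the 3-benzyloxy group and ortho to the carboxyl, the usual site for 3,4-dialkoxybenzoic acids, while NaOAc takes up HBr so that the benzyl ethers are not cleaved.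

**Step 2**
Reactants: 2 4,5-bis(benzyloxy)-2-bromobenzoic acid; 3 phloroglucinol
Product: 5 8,9-bis(benzyloxy)-1,3-dihydroxy-6H-benzo[c]chromen-6-one, via biaryl hydroxy acid 4 (not isolated)
Conditions: 3 (3 equiv), NaOH, H2O, 100 °C; CuSO4 (10 mol%, aq.), 100 °C; then aq. HCl
Reagents that add atoms: none
Why: In this Hurtley reaction copper catalysis, assisted by the ortho carboxylate, joins a ring carbon of the phloroglucinol anion to the carbon bearing bromine, and the hydroxy acid lactonises onto a flanking hydroxyl on acidification; the threefold symmetry of 3 leaves no regiochemical choice and benzyl ethers tolerate hot aqueous alkali.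

**Step 3**
Reactants: 5 8,9-bis(benzyloxy)-1,3-dihydroxy-6H-benzo[c]chromen-6-one
Product: 6 3-(allyloxy)-8,9-bis(benzyloxy)-1-hydroxy-6H-benzo[c]chromen-6-one
Conditions: allyl bromide (1.05 equiv), K2CO3 (1.1 equiv), DMF, 0 °C to rt
Reagents that add atoms: allyl bromide, C=CCBr
Why: Williamson etherification with a limiting amount of halide should take the unhindered 3-hydroxyl (para to the biaryl bond) ahead of the 1-hydroxyl, which sits in the bay region against H-10, the same preference that 5,7-dihydroxycoumarins show for their 7-oxygen.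

**Step 4**
Reactants: 6 3-(allyloxy)-8,9-bis(benzyloxy)-1-hydroxy-6H-benzo[c]chromen-6-one
Product: 7 3-(allyloxy)-1,8,9-tris(benzyloxy)-6H-benzo[c]chromen-6-one
Conditions: BnBr (1.5 equiv), K2CO3, DMF, 60 °C
Reagents that add atoms: benzyl bromide, BrCc1ccccc1
Why: Williamson etherification of the remaining, hindered phenol under slightly more forcing anhydrous conditions, which the lactone and the allyl ether should tolerate.

**Step 5**
Reactants: 8 1-(2,4,6-trihydroxyphenyl)ethanone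
Product: 9 1-[2,4-bis(benzyloxy)-6-hydroxyphenyl]ethanone
Conditions: BnBr (2.1 equiv), K2CO3, DMF, rt
Reagents that add atoms: benzyl bromide, BrCc1ccccc1
Why: Williamson etherification should stop at the diether because the hydroxyl hydrogen-bonded to the acetyl carbonyl is the least nucleophilic of the three.

**Step 6**
Reactants: 7 3-(allyloxy)-1,8,9-tris(benzyloxy)-6H-benzo[c]chromen-6-one; 9 1-[2,4-bis(benzyloxy)-6-hydroxyphenyl]ethanone
Product: 11 2-{2-[4-(allyloxy)-2-(benzyloxy)-6-hydroxyphenyl]-4,5-bis(benzyloxy)phenyl}-5,7-bis(benzyloxy)-4H-chromen-4-one, via 1,3-diketone 10 (not isolated)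
Conditions: 9 (1.3 equiv), LiN(SiMe3)2 (4 equiv), THF, −78 to −10 °C; 7, THF, −78 °C to rt; aq. HCl; then p-TsOH·H2O (cat.), toluene, 90 °C
Reagents that add atoms: none
Why: LiN(SiMe3)2 turns 9 into its dilithium phenoxide–enolate, whose carbon adds to the lactone carbonyl of 7; the tetrahedral adduct collapses with loss of the ring A phenoxide, and the resulting 1,3-diketone 10 is deprotonated at once, which blocks retro-Claisen return to the lactone. This is a crossed Claisen acylation of a ketone enolate by a phenolic lactone, the intermolecular counterpart of the Baker–Venkataraman acyl transfer, with the six-membered biaryl lactone acting as an internally activated aryl ester. Under acid the acetophenone hydroxyl adds to the aroyl carbonyl in a 6-exo-trig closure and loss of water gives the aromatic 4-pyranone ring, so that C2–C3 and O1–C2 of the flavone are formed in this step. No stereocentre is created. The step needs C-acylation and not O-acylation, which the dianion secures because any O-aroyl ester would rearrange to the same diketone under the base. It also needs closure by the acetophenone hydroxyl and not by the freed ring A phenol, which is expected because only the former can dehydrate to an aromatic pyranone while the hemiketal from the latter forms reversibly.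

**Step 7**
Reactants: 11 2-{2-[4-(allyloxy)-2-(benzyloxy)-6-hydroxyphenyl]-4,5-bis(benzyloxy)phenyl}-5,7-bis(benzyloxy)-4H-chromen-4-one
Product: 12 2-{2-[4-(allyloxy)-2,6-bis(benzyloxy)phenyl]-4,5-bis(benzyloxy)phenyl}-5,7-bis(benzyloxy)-4H-chromen-4-one
Conditions: BnBr (1.5 equiv), K2CO3, DMF, 50 °C
Reagents that add atoms: benzyl bromide, BrCc1ccccc1
Why: Williamson etherification of the only free phenol makes the two flanking oxygens of ring A alike, so that the two ring carbons next to the para oxygen become equivalent; the flavone is stable to carbonate in DMF.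

**Step 8**
Reactants: 12 2-{2-[4-(allyloxy)-2,6-bis(benzyloxy)phenyl]-4,5-bis(benzyloxy)phenyl}-5,7-bis(benzyloxy)-4H-chromen-4-one
Product: 13 2-{2-[2,6-bis(benzyloxy)-4-hydroxyphenyl]-4,5-bis(benzyloxy)phenyl}-5,7-bis(benzyloxy)-4H-chromen-4-one
Conditions: Pd(PPh3)4 (5 mol%), morpholine (5 equiv), THF, rt
Reagents that add atoms: none
Why: Tsuji–Trost deallylation: zerovalent palladium ionises the aryl allyl ether to a π-allyl complex and the phenoxide, morpholine captures the allyl group, and benzyl ethers and the flavone are not touched.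

**Step 9**
Reactants: 13 2-{2-[2,6-bis(benzyloxy)-4-hydroxyphenyl]-4,5-bis(benzyloxy)phenyl}-5,7-bis(benzyloxy)-4H-chromen-4-one
Product: 14 2-{2-[2,6-bis(benzyloxy)-4-hydroxy-3-iodophenyl]-4,5-bis(benzyloxy)phenyl}-5,7-bis(benzyloxy)-4H-chromen-4-one
Conditions: N-iodosuccinimide (1.0 equiv), CH2Cl2, −20 to 0 °C
Reagents that add atoms: N-iodosuccinimide, O=C1CCC(=O)N1I
Why: Electrophilic aromatic iodination should occur ortho to the free phenol on ring A, by far the most electron-rich ring (the flavone benzo ring is deactivated by its carbonyl), and the two ortho positions are equivalent, so mono-iodination gives one constitution.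

**Step 10**
Reactants: 14 2-{2-[2,6-bis(benzyloxy)-4-hydroxy-3-iodophenyl]-4,5-bis(benzyloxy)phenyl}-5,7-bis(benzyloxy)-4H-chromen-4-one
Product: 16 2-{2-[3-acetyl-2,6-bis(benzyloxy)-4-hydroxyphenyl]-4,5-bis(benzyloxy)phenyl}-5,7-bis(benzyloxy)-4H-chromen-4-one, via enol ether 15 (not isolated)
Conditions: CH2=C(OEt)SnBu3 (1.5 equiv), Pd(PPh3)4 (5 mol%), toluene, 100 °C; then 1 M aq. HCl, THF, rt
Reagents that add atoms: tributyl(1-ethoxyvinyl)stannane, CCCC[Sn](CCCC)(CCCC)C(=C)OCC; water, O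
Why: Stille coupling of the aryl iodide with an acetyl anion equivalent under zerovalent palladium catalysis, then mild acid hydrolysis of the enol ether, places the acetyl group exactly at the iodinated carbon without any Lewis acid that could cleave benzyl ethers.

**Step 11**
Reactants: 16 2-{2-[3-acetyl-2,6-bis(benzyloxy)-4-hydroxyphenyl]-4,5-bis(benzyloxy)phenyl}-5,7-bis(benzyloxy)-4H-chromen-4-one
Product: 18 2-{4,5-bis(benzyloxy)-2-[5,7-bis(benzyloxy)-4-oxo-4H-chromen-6-yl]phenyl}-5,7-bis(benzyloxy)-4H-chromen-4-one, via enaminone 17 (not isolated)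
Conditions: Me2NCH(OMe)2 (3 equiv), toluene, 90 °C; then AcOH, 70 °C
Reagents that add atoms: N,N-dimethylformamide dimethyl acetal, COC(OC)N(C)C
Why: Standard chromone synthesis: condensation of the methyl ketone with the amide acetal gives the enaminone, and under acid the ortho hydroxyl adds to its β-carbon (6-endo-trig) with loss of dimethylamine; only the para oxygen of ring A is free, so the aryl group ends up at C6.

**Step 12**
Reactants: 18 2-{4,5-bis(benzyloxy)-2-[5,7-bis(benzyloxy)-4-oxo-4H-chromen-6-yl]phenyl}-5,7-bis(benzyloxy)-4H-chromen-4-one; 19 4-(benzyloxy)phenylboronic acid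
Product: 20 (2R)-5,7-bis(benzyloxy)-2-[4-(benzyloxy)phenyl]-6-{4,5-bis(benzyloxy)-2-[5,7-bis(benzyloxy)-4-oxo-4H-chromen-2-yl]phenyl}-2,3-dihydro-4H-chromen-4-one
Conditions: 19 (3 equiv), Pd(OCOCF3)2 (10 mol%), (S)-4-tert-butyl-2-(pyridin-2-yl)-4,5-dihydro-1,3-oxazole (12 mol%), NH4PF6 (30 mol%), H2O (5 equiv), ClCH2CH2Cl, 60 °C
Reagents that add atoms: none
Why: Asymmetric conjugate addition of an arylboronic acid (Hayashi–Miyaura type, with a cationic complex of divalent palladium): transmetalation gives an aryl–palladium species that inserts the chromone C2=C3 bond on the face left open by the tert-butyl group of the (S)-ligand, which sets C2 as R, and protonolysis of the palladium enolate releases the flavanone; the flavone unit, a β,β-disubstituted enone, should not react.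

**Step 13**
Reactants: 20 (2R)-5,7-bis(benzyloxy)-2-[4-(benzyloxy)phenyl]-6-{4,5-bis(benzyloxy)-2-[5,7-bis(benzyloxy)-4-oxo-4H-chromen-2-yl]phenyl}-2,3-dihydro-4H-chromen-4-one
Product: 21 (2R)-6-[2-(5,7-dihydroxy-4-oxo-4H-chromen-2-yl)-4,5-dihydroxyphenyl]-5,7-dihydroxy-2-(4-hydroxyphenyl)-2,3-dihydro-4H-chromen-4-one
Conditions: H2 (1 atm), Pd/C (10% Pd), THF–MeOH, rt
Reagents that add atoms: none
Why: Catalytic hydrogenolysis should cleave all seven benzyl ethers under neutral conditions, which avoid the base-mediated ring opening that would racemise C2, while the flavone double bond and both aryl ketones are expected to survive at ambient pressure and temperature.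

**Compound list**
1 | 3,4-bis(benzyloxy)benzoic acid | OC(=O)c1ccc(OCc2ccccc2)c(OCc2ccccc2)c1 | starting material
2 | 4,5-bis(benzyloxy)-2-bromobenzoic acid | OC(=O)c1cc(OCc2ccccc2)c(OCc2ccccc2)cc1Br | intermediate
3 | phloroglucinol (benzene-1,3,5-triol) | Oc1cc(O)cc(O)c1 | starting material
4 | 4,5-bis(benzyloxy)-2-(2,4,6-trihydroxyphenyl)benzoic acid | OC(=O)c1cc(OCc2ccccc2)c(OCc2ccccc2)cc1-c1c(O)cc(O)cc1O | intermediate
5 | 8,9-bis(benzyloxy)-1,3-dihydroxy-6H-benzo[c]chromen-6-one | O=C1Oc2cc(O)cc(O)c2-c2cc(OCc3ccccc3)c(OCc3ccccc3)cc12 | intermediate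
6 | 3-(allyloxy)-8,9-bis(benzyloxy)-1-hydroxy-6H-benzo[c]chromen-6-one | O=C1Oc2cc(OCC=C)cc(O)c2-c2cc(OCc3ccccc3)c(OCc3ccccc3)cc12 | intermediate
7 | 3-(allyloxy)-1,8,9-tris(benzyloxy)-6H-benzo[c]chromen-6-one | O=C1Oc2cc(OCC=C)cc(OCc3ccccc3)c2-c2cc(OCc3ccccc3)c(OCc3ccccc3)cc12 | intermediate
8 | 1-(2,4,6-trihydroxyphenyl)ethanone | CC(=O)c1c(O)cc(O)cc1O | starting material
9 | 1-[2,4-bis(benzyloxy)-6-hydroxyphenyl]ethanone | CC(=O)c1c(O)cc(OCc2ccccc2)cc1OCc1ccccc1 | intermediate
10 | 1-{2-[4-(allyloxy)-2-(benzyloxy)-6-hydroxyphenyl]-4,5-bis(benzyloxy)phenyl}-3-[2,4-bis(benzyloxy)-6-hydroxyphenyl]propane-1,3-dione | O=C(CC(=O)c1cc(OCc2ccccc2)c(OCc2ccccc2)cc1-c1c(O)cc(OCC=C)cc1OCc1ccccc1)c1c(O)cc(OCc2ccccc2)cc1OCc1ccccc1 | intermediate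
11 | 2-{2-[4-(allyloxy)-2-(benzyloxy)-6-hydroxyphenyl]-4,5-bis(benzyloxy)phenyl}-5,7-bis(benzyloxy)-4H-chromen-4-one | O=c1cc(-c2cc(OCc3ccccc3)c(OCc3ccccc3)cc2-c2c(O)cc(OCC=C)cc2OCc2ccccc2)oc2cc(OCc3ccccc3)cc(OCc3ccccc3)c12 | intermediate
12 | 2-{2-[4-(allyloxy)-2,6-bis(benzyloxy)phenyl]-4,5-bis(benzyloxy)phenyl}-5,7-bis(benzyloxy)-4H-chromen-4-one | C=CCOc1cc(OCc2ccccc2)c(-c2cc(OCc3ccccc3)c(OCc3ccccc3)cc2-c2cc(=O)c3c(OCc4ccccc4)cc(OCc4ccccc4)cc3o2)c(OCc2ccccc2)c1 | intermediate
13 | 2-{2-[2,6-bis(benzyloxy)-4-hydroxyphenyl]-4,5-bis(benzyloxy)phenyl}-5,7-bis(benzyloxy)-4H-chromen-4-one | Oc1cc(OCc2ccccc2)c(-c2cc(OCc3ccccc3)c(OCc3ccccc3)cc2-c2cc(=O)c3c(OCc4ccccc4)cc(OCc4ccccc4)cc3o2)c(OCc2ccccc2)c1 | intermediate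
14 | 2-{2-[2,6-bis(benzyloxy)-4-hydroxy-3-iodophenyl]-4,5-bis(benzyloxy)phenyl}-5,7-bis(benzyloxy)-4H-chromen-4-one | Oc1cc(OCc2ccccc2)c(-c2cc(OCc3ccccc3)c(OCc3ccccc3)cc2-c2cc(=O)c3c(OCc4ccccc4)cc(OCc4ccccc4)cc3o2)c(OCc2ccccc2)c1I | intermediate
15 | 2-{2-[2,6-bis(benzyloxy)-3-(1-ethoxyvinyl)-4-hydroxyphenyl]-4,5-bis(benzyloxy)phenyl}-5,7-bis(benzyloxy)-4H-chromen-4-one | CCOC(=C)c1c(O)cc(OCc2ccccc2)c(-c2cc(OCc3ccccc3)c(OCc3ccccc3)cc2-c2cc(=O)c3c(OCc4ccccc4)cc(OCc4ccccc4)cc3o2)c1OCc1ccccc1 | intermediate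
16 | 2-{2-[3-acetyl-2,6-bis(benzyloxy)-4-hydroxyphenyl]-4,5-bis(benzyloxy)phenyl}-5,7-bis(benzyloxy)-4H-chromen-4-one | CC(=O)c1c(O)cc(OCc2ccccc2)c(-c2cc(OCc3ccccc3)c(OCc3ccccc3)cc2-c2cc(=O)c3c(OCc4ccccc4)cc(OCc4ccccc4)cc3o2)c1OCc1ccccc1 | intermediate
17 | 2-{2-[2,6-bis(benzyloxy)-3-[(2E)-3-(dimethylamino)prop-2-enoyl]-4-hydroxyphenyl]-4,5-bis(benzyloxy)phenyl}-5,7-bis(benzyloxy)-4H-chromen-4-one | CN(C)/C=C/C(=O)c1c(O)cc(OCc2ccccc2)c(-c2cc(OCc3ccccc3)c(OCc3ccccc3)cc2-c2cc(=O)c3c(OCc4ccccc4)cc(OCc4ccccc4)cc3o2)c1OCc1ccccc1 | intermediate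
18 | 2-{4,5-bis(benzyloxy)-2-[5,7-bis(benzyloxy)-4-oxo-4H-chromen-6-yl]phenyl}-5,7-bis(benzyloxy)-4H-chromen-4-one | O=c1ccoc2cc(OCc3ccccc3)c(-c3cc(OCc4ccccc4)c(OCc4ccccc4)cc3-c3cc(=O)c4c(OCc5ccccc5)cc(OCc5ccccc5)cc4o3)c(OCc3ccccc3)c12 | intermediate
19 | 4-(benzyloxy)phenylboronic acid | OB(O)c1ccc(OCc2ccccc2)cc1 | starting material
20 | (2R)-5,7-bis(benzyloxy)-2-[4-(benzyloxy)phenyl]-6-{4,5-bis(benzyloxy)-2-[5,7-bis(benzyloxy)-4-oxo-4H-chromen-2-yl]phenyl}-2,3-dihydro-4H-chromen-4-one | O=C1C[C@H](c2ccc(OCc3ccccc3)cc2)Oc2cc(OCc3ccccc3)c(-c3cc(OCc4ccccc4)c(OCc4ccccc4)cc3-c3cc(=O)c4c(OCc5ccccc5)cc(OCc5ccccc5)cc4o3)c(OCc3ccccc3)c21 | intermediate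
21 | (2R)-6-[2-(5,7-dihydroxy-4-oxo-4H-chromen-2-yl)-4,5-dihydroxyphenyl]-5,7-dihydroxy-2-(4-hydroxyphenyl)-2,3-dihydro-4H-chromen-4-one | O=C1C[C@H](c2ccc(O)cc2)Oc2cc(O)c(-c3cc(O)c(O)cc3-c3cc(=O)c4c(O)cc(O)cc4o3)c(O)c21 | target

**Step count**
Total: 13 steps. Longest linear sequence: 12 steps (steps 1–4 and 6–13, from 1); step 5 is a one-step side branch.

**Steps most likely to fail**

Step 6. The lactone may re-form by retro-Claisen cleavage before the diketone is trapped as its enolate, or the freed ring A phenol may compete for the aroyl carbonyl during the acid stage, so that conversion to the flavone stalls. The fallback separates lactone opening from acylation and uses the classical intramolecular acyl transfer. It sets out from 7. Opening with KOH in DMSO–water and trapping of the dianion with benzyl bromide should give benzyl 2-[4-(allyloxy)-2,6-bis(benzyloxy)phenyl]-4,5-bis(benzyloxy)benzoate F1. Saponification (LiOH, THF–MeOH–H2O) should give 2-[4-(allyloxy)-2,6-bis(benzyloxy)phenyl]-4,5-bis(benzyloxy)benzoic acid F2. Esterification with 9 (carbodiimide, DMAP, CH2Cl2) should give 2-acetyl-3,5-bis(benzyloxy)phenyl 2-[4-(allyloxy)-2,6-bis(benzyloxy)phenyl]-4,5-bis(benzyloxy)benzoate F3. Baker–Venkataraman rearrangement (KOH, pyridine, 50 °C) should give 1-{2-[4-(allyloxy)-2,6-bis(benzyloxy)phenyl]-4,5-bis(benzyloxy)phenyl}-3-[2,4-bis(benzyloxy)-6-hydroxyphenyl]propane-1,3-dione F4. Cyclodehydration (p-TsOH, toluene, 90 °C) then comes back to the route at 12, and step 7 is no longer needed.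

Step 12. Insertion into the hindered, electron-rich 5-alkoxychromone may be slow, so that protodeboronation outruns addition, and facial discrimination may be poor. The fallback builds the heterocycle by oxa-Michael closure and obtains the enantiomer by resolution. It sets out from 16. Claisen–Schmidt condensation with 4-(benzyloxy)benzaldehyde (Ba(OH)2, MeOH–THF, 40 °C) should give (2E)-1-{2,4-bis(benzyloxy)-3-[4,5-bis(benzyloxy)-2-(5,7-bis(benzyloxy)-4-oxo-4H-chromen-2-yl)phenyl]-6-hydroxyphenyl}-3-[4-(benzyloxy)phenyl]prop-2-en-1-one F5. Cyclisation (NaOAc, EtOH, reflux) should give the racemic flavanone, rac-5,7-bis(benzyloxy)-2-[4-(benzyloxy)phenyl]-6-{4,5-bis(benzyloxy)-2-[5,7-bis(benzyloxy)-4-oxo-4H-chromen-2-yl]phenyl}-2,3-dihydro-4H-chromen-4-one F6. Preparative chromatography on a chiral stationary phase then comes back to the route at 20. The other enantiomer, (2S)-5,7-bis(benzyloxy)-2-[4-(benzyloxy)phenyl]-6-{4,5-bis(benzyloxy)-2-[5,7-bis(benzyloxy)-4-oxo-4H-chromen-2-yl]phenyl}-2,3-dihydro-4H-chromen-4-one F7, can be racemised with base through the chalcone and recycled. Steps 11 and 12 are bypassed.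

Step 3. Site selectivity between the two phenols may be lost, with alkylation of the bay-region hydroxyl or double allylation. The fallback uses a far bulkier electrophile for the site-selective event and exchanges the group later. It sets out from 5. Silylation (t-BuPh2SiCl, imidazole, DMF, 0 °C) should give 8,9-bis(benzyloxy)-3-[(tert-butyldiphenylsilyl)oxy]-1-hydroxy-6H-benzo[c]chromen-6-one F8. Mitsunobu etherification with benzyl alcohol (PPh3, diisopropyl azodicarboxylate, THF) should give 1,8,9-tris(benzyloxy)-3-[(tert-butyldiphenylsilyl)oxy]-6H-benzo[c]chromen-6-one F9. Fluoride-triggered desilylation with alkylation of the phenoxide in the same flask (CsF, allyl bromide, DMF) comes back to the route at 7.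

**Further compounds**
F1 | step 6 | benzyl 2-[4-(allyloxy)-2,6-bis(benzyloxy)phenyl]-4,5-bis(benzyloxy)benzoate | O=C(OCc1ccccc1)c1cc(OCc2ccccc2)c(OCc2ccccc2)cc1-c1c(OCc2ccccc2)cc(OCC=C)cc1OCc1ccccc1
F2 | step 6 | 2-[4-(allyloxy)-2,6-bis(benzyloxy)phenyl]-4,5-bis(benzyloxy)benzoic acid | OC(=O)c1cc(OCc2ccccc2)c(OCc2ccccc2)cc1-c1c(OCc2ccccc2)cc(OCC=C)cc1OCc1ccccc1
F3 | step 6 | 2-acetyl-3,5-bis(benzyloxy)phenyl 2-[4-(allyloxy)-2,6-bis(benzyloxy)phenyl]-4,5-bis(benzyloxy)benzoate | CC(=O)c1c(OC(=O)c2cc(OCc3ccccc3)c(OCc3ccccc3)cc2-c2c(OCc3ccccc3)cc(OCC=C)cc2OCc2ccccc2)cc(OCc2ccccc2)cc1OCc1ccccc1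
F4 | step 6 | 1-{2-[4-(allyloxy)-2,6-bis(benzyloxy)phenyl]-4,5-bis(benzyloxy)phenyl}-3-[2,4-bis(benzyloxy)-6-hydroxyphenyl]propane-1,3-dione | O=C(CC(=O)c1cc(OCc2ccccc2)c(OCc2ccccc2)cc1-c1c(OCc2ccccc2)cc(OCC=C)cc1OCc1ccccc1)c1c(O)cc(OCc2ccccc2)cc1OCc1ccccc1
F5 | step 12 | (2E)-1-{2,4-bis(benzyloxy)-3-[4,5-bis(benzyloxy)-2-(5,7-bis(benzyloxy)-4-oxo-4H-chromen-2-yl)phenyl]-6-hydroxyphenyl}-3-[4-(benzyloxy)phenyl]prop-2-en-1-one | O=C(/C=C/c1ccc(OCc2ccccc2)cc1)c1c(O)cc(OCc2ccccc2)c(-c2cc(OCc3ccccc3)c(OCc3ccccc3)cc2-c2cc(=O)c3c(OCc4ccccc4)cc(OCc4ccccc4)cc3o2)c1OCc1ccccc1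
F6 | step 12 | rac-5,7-bis(benzyloxy)-2-[4-(benzyloxy)phenyl]-6-{4,5-bis(benzyloxy)-2-[5,7-bis(benzyloxy)-4-oxo-4H-chromen-2-yl]phenyl}-2,3-dihydro-4H-chromen-4-one | O=C1CC(c2ccc(OCc3ccccc3)cc2)Oc2cc(OCc3ccccc3)c(-c3cc(OCc4ccccc4)c(OCc4ccccc4)cc3-c3cc(=O)c4c(OCc5ccccc5)cc(OCc5ccccc5)cc4o3)c(OCc3ccccc3)c21
F7 | step 12 | (2S)-5,7-bis(benzyloxy)-2-[4-(benzyloxy)phenyl]-6-{4,5-bis(benzyloxy)-2-[5,7-bis(benzyloxy)-4-oxo-4H-chromen-2-yl]phenyl}-2,3-dihydro-4H-chromen-4-one | O=C1C[C@@H](c2ccc(OCc3ccccc3)cc2)Oc2cc(OCc3ccccc3)c(-c3cc(OCc4ccccc4)c(OCc4ccccc4)cc3-c3cc(=O)c4c(OCc5ccccc5)cc(OCc5ccccc5)cc4o3)c(OCc3ccccc3)c21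
F8 | step 3 | 8,9-bis(benzyloxy)-3-[(tert-butyldiphenylsilyl)oxy]-1-hydroxy-6H-benzo[c]chromen-6-one | O=C1Oc2cc(O[Si](c3ccccc3)(c3ccccc3)C(C)(C)C)cc(O)c2-c2cc(OCc3ccccc3)c(OCc3ccccc3)cc12
F9 | step 3 | 1,8,9-tris(benzyloxy)-3-[(tert-butyldiphenylsilyl)oxy]-6H-benzo[c]chromen-6-one | O=C1Oc2cc(O[Si](c3ccccc3)(c3ccccc3)C(C)(C)C)cc(OCc3ccccc3)c2-c2cc(OCc3ccccc3)c(OCc3ccccc3)cc12
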